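Set the last maple reading, 43.1 % at 25.0 h, beside what the main step by itself gives at that time, and you see that the maple flask falls behind a plain second-order reaction.

| setting | maple | ash | birch | winter | dusk | midnight | autumn |
|---|---|---|---|---|---|---|---|
| electrophile | 0.050 M | 0.034 M | 0.075 M | 0.050 M | 0.050 M | 0.050 M | 0.050 M |
| nucleophile | 1.1 equiv | 1.1 equiv | 1.1 equiv | 1.10 equiv | 1.10 equiv | 1.10 equiv | 1.10 equiv |
| free base | 1.2 equiv | 1.2 equiv | 1.2 equiv | 1.20 equiv | 1.20 equiv | 1.20 equiv (fed, over 32.0 h) | 1.20 equiv |
| remark | run made earlier | run made earlier | run made earlier | a single well-mixed tank run continuously and read at steady state, 40 h in it on average | one stirred flow tank at steady state, fed with the mixture as stated, mean residence time 200 h | a stirred flask in which free base is dosed at a steady rate over 32.0 h without added volume, worked up at 40 h | a closed flask charged with all of it at once and left for 40 h |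
| time |  |  |  |  |  | 40 h | 40 h |

| run | time / h | target / % |
|---|---|---|
| maple | 1.33 | 5.7 |
| maple | 4.00 | 15.0 |
| maple | 6.00 | 18.8 |
| maple | 10.0 | 26.5 |
| maple | 15.0 | 35.8 |
| maple | 20.0 | 38.4 |
| maple | 25.0 | 43.1 |
| ash | 2.50 | 8.0 |
| ash | 4.00 | 12.2 |
| ash | 6.00 | 16.0 |
| ash | 10.0 | 21.4 |
| ash | 15.0 | 28.9 |
| ash | 20.0 | 34.4 |
| ash | 30.0 | 40.5 |
| birch | 2.50 | 14.5 |
| birch | 4.00 | 20.0 |
| birch | 6.00 | 25.8 |
| birch | 10.0 | 35.3 |
| birch | 15.0 | 41.5 |
| birch | 20.0 | 46.8 |
| birch | 30.0 | 51.7 |

(each reading ± 1 percentage point)

- the stated concentrations are those of everything mixed, before any reaction; amounts are the same in each set-up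
- the feed brings no volume worth counting
- the earlier runs were made in a closed, stirred flask

- the set-up with the highest amount of target at the outlet or at the end, in percent of the electrophile put in ("none" if the first two lie within 2 percentage points) (winter / dusk / midnight / autumn / none)
- amount of target at the outlet or at the end, in percent of the electrophile put in, winter
- amount of target at the outlet or at the end, in percent of the electrophile put in, dusk
- amount of target at the outlet or at the end, in percent of the electrophile put in, midnight
- amount of target at the outlet or at the end, in percent of the electrophile put in, autumn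

Build it up, with x the fraction of electrophile turned into target and θ = k[electrophile]t, where [electrophile] is the charged value. First take the main step by itself, with the 15.0 % reading at 4.00 h setting k:

dx/dθ = (1 − x)(1.10 − x), k = 0.796 M⁻¹ h⁻¹

That integrates to 53.5 % at 25.0 h, more than the maple reading.

Now add one process. Suppose the acid set free takes a second nucleophile, so that each target costs two. The nucleophile becomes the limiting reagent, and you get the two-for-one ceiling, half the nucleophile charge counted on the electrophile, 55.0 %, below full conversion:

dx/dθ = (1 − x)(1.10 − 2x), k = 0.859 M⁻¹ h⁻¹

Here k comes from the last maple reading. The clock 1/(k[electrophile]) is 23.3 h at 0.050 M. Birch, which played no part in this, comes out at 50.2 % against 51.7 % read, a gap of 1.5 percentage points on a scatter of 1 point.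

The rest, free base and any side path, I leave out, since that gap shows nothing I can read. My figures, with θ = 1.72 for 40 h:

autumn 49.0 %, and midnight the same

winter, from the tank balance x = θ(1 − x)(1.10 − 2x): 37.5 %

dusk, with θ = 8.59: 49.3 %

Dusk is my weakest figure, as it runs far past the last reading.

The forecast lies near my figures on winter at 39.5 %, autumn at 50 % and dusk at 50 %, but it parts from me on midnight, 61 %, and names midnight: “slow dosing starves the side reaction”.

    nucleophile + acid set free ⇌ protonated nucleophile, settled at all times (K = 13000 M⁻¹)
    acid set free + free base ⇌ salt of the base (K = 5200 M⁻¹, k = 11.0 M⁻¹ h⁻¹)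
    electrophile + nucleophile → acid set free + target (k = 0.850 M⁻¹ h⁻¹)
    electrophile + acid set free → side product (k = 0.950 M⁻¹ h⁻¹)

The flasks give winter 38.4 %, dusk 58.6 %, midnight 49.7 % and autumn 50.0 %, so dusk leads. Autumn stays under the ceiling of 55.0 %, while dusk passes it by 3.6 points, and autumn left until 400 h reaches 84.1 %. In autumn, free base takes acid set free with a forward half-life of 1.1 h, the way back not counted, while at the start, with the nucleophile as charged, protonated nucleophile stands at 720 to one of free acid. Multiplied, these give a first estimate from the start charge of 751 h as the forward half-life of acid held on the nucleophile, against 40 h in autumn.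

(All runs were computed for substances that don't exist; the scatter is artificial.)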